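**Retrosynthetic overview**
1. Target 13 ⇐ 12 by one global hydrogenolysis (ten O-benzyl groups and the C8 bromine cap of the lower unit).
2. 12 ⇐ 6 + 10: the interflavan C4(upper)–C6(lower) bond is made by a new arylative opening of the flav-3-ene β-oxide 11, which also sets C3–OH and C4 of the upper unit (2,3-trans-3,4-trans).
3. 6 ⇐ 5 ⇐ racemic 4 ⇐ 3 ⇐ 1 + 2: the upper unit is built de novo; its ring C is closed by oxa-Michael addition, C2 is fixed by a transfer-hydrogenation kinetic resolution, and dehydration gives the flav-3-ene.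
4. 10 ⇐ 7: the lower unit comes from (+)-gallocatechin (rings A, C and B bought intact) by O-benzylation, C8 bromination and 3-O-benzylation.
5. Ring order: ring C of the upper unit (step 2), then the transient oxirane (step 8); no other ring is formed.

Assumption: the SMILES is read as robinetinidol-(4α→6)-gallocatechin, upper unit (2R,3S,4S) and lower unit (2R,3S), and (+)-gallocatechin 7 is bought as the single (2R,3S) enantiomer.

**Route**

Step 1
Reactants: 1 4'-benzyloxy-2'-hydroxyacetophenone; 2 3,4,5-tris(benzyloxy)benzaldehyde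
Product: 3 (E)-1-[4-(benzyloxy)-2-hydroxyphenyl]-3-[3,4,5-tris(benzyloxy)phenyl]prop-2-en-1-one (2'-hydroxychalcone)
Conditions: KOH (50% aq), EtOH/THF, rt, 36 h
Reagents that add atoms: none
Why: Claisen–Schmidt aldol condensation of a methyl ketone with a non-enolisable aldehyde gives the conjugated (E)-enone after loss of water, and benzyl ethers are inert to hydroxide.

Step 2
Reactants: 3 the 2'-hydroxychalcone
Product: 4 racemic 7-(benzyloxy)-2-[3,4,5-tris(benzyloxy)phenyl]chroman-4-one (flavanone)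
Conditions: NaOAc, EtOH/THF, reflux, 24 h (recovered 3 recycled)
Reagents that add atoms: none
Why: base-mediated 6-endo intramolecular oxa-Michael addition of the 2'-OH (chalcone–flavanone isomerisation) closes ring C of the upper unit; C2 is formed as a racemate here and is resolved in step 3.

Step 3
Reactants: 4 racemic flavanone
Product: 5 (2S,4S)-7-(benzyloxy)-2-[3,4,5-tris(benzyloxy)phenyl]chroman-4-ol (2,4-cis)
Conditions: RuCl(p-cymene)[(S,S)-TsDPEN] (1 mol%), HCO2H/Et3N (5:2), EtOAc, 40 °C, stopped at about 50% conversion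
Reagents that add atoms: none
Why: Noyori–Ikariya asymmetric transfer hydrogenation used as a kinetic resolution: the (S,S) catalyst sets C4 as S (as for 4-chromanone) and this hydride delivery is anti to the C2 aryl group only in (2S)-4, so the (2S) enantiomer alone is reduced to the 2,4-cis alcohol while (2R)-4 is recovered and re-racemised under the step 2 conditions.

Step 4
Reactants: 5 (2S,4S)-flavan-4-ol
Product: 6 (2S)-7-(benzyloxy)-2-[3,4,5-tris(benzyloxy)phenyl]-2H-chromene (flav-3-ene)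
Conditions: Ph2S[OC(CF3)2Ph]2 (Martin sulfurane, 1.3 equiv), CH2Cl2, 0 °C → rt, dark; Et3N-deactivated silica
Reagents that add atoms: none
Why: sulfurane dehydration of the electron-rich benzylic alcohol (E1/E2-type elimination toward C3) runs without acid, so the acid-sensitive flavene survives and the C2 stereocentre, which is not involved, is kept.

Step 5
Reactants: 7 (+)-gallocatechin
Product: 8 (2R,3S)-5,7-bis(benzyloxy)-2-[3,4,5-tris(benzyloxy)phenyl]chroman-3-ol
Conditions: BnBr (5.3 equiv), K2CO3 (6 equiv), degassed DMF, Ar, 0 °C → rt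
Reagents that add atoms: benzyl bromide, BrCc1ccccc1
Why: Williamson ether synthesis; carbonate deprotonates only the five phenols and not the C3 alcohol, and the mild base at or below rt avoids C2 epimerisation.

Step 6
Reactants: 8 penta-O-benzyl-gallocatechin
Product: 9 (2R,3S)-5,7-bis(benzyloxy)-8-bromo-2-[3,4,5-tris(benzyloxy)phenyl]chroman-3-ol
Conditions: NBS (1.0 equiv), CH2Cl2, −78 → 0 °C
Reagents that add atoms: N-bromosuccinimide, O=C1CCC(=O)N1Br
Why: electrophilic aromatic bromination goes to C8, the most reactive position of a 5,7-dialkoxyflavan ring A, which leaves C6 as the only free carbon of that ring for the later coupling.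

Step 7
Reactants: 9 8-bromo-penta-O-benzyl-gallocatechin
Product: 10 (2R,3S)-3,5,7-tris(benzyloxy)-8-bromo-2-[3,4,5-tris(benzyloxy)phenyl]chroman
Conditions: NaH (1.5 equiv), BnBr (1.5 equiv), Bu4NI (cat.), THF/DMF, 0 °C → rt
Reagents that add atoms: benzyl bromide, BrCc1ccccc1
Why: Williamson O-alkylation of the C3 alcohol removes the only O-nucleophile of the lower unit before the coupling; the aryl bromide and both stereocentres are untouched.

Step 8
Reactants: 6 (2S)-flav-3-ene; 10 8-bromo-hexa-O-benzyl-gallocatechin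
Product: 12 7,3',4',5'-tetra-O-benzyl-robinetinidol-(4α→6)-(8-bromo-3,5,7,3',4',5'-hexa-O-benzyl-gallocatechin), via trans-flav-3-ene oxide 11 (not isolated)
Conditions: DMDO (1.1 equiv, acetone), CH2Cl2, 4 Å MS, −40 °C; volatiles removed cold; then 10 (1.5 equiv), (CF3)2CHOH (10 equiv), CH2Cl2, −40 → −10 °C
Reagents that add atoms: dimethyldioxirane, CC1(C)OO1
Why: Proposed new method: interflavan C4–C6 bond formation by stereoinvertive Friedel–Crafts opening of a flav-3-ene oxide — DMDO epoxidises the styrenyl C3=C4 bond of 6 on the face anti to the C2 aryl group to give the β-oxide 11, whose C4–O bond is benzylic and conjugated to the para 7-benzyloxy group and the ortho ring oxygen, so hydrogen bonding from (CF3)2CHOH is enough to polarise it selectively; C6 of 10, the only unsubstituted carbon of its phloroglucinol-type ring A (C8 carries Br), attacks C4 from the α face in an SN2-like or tight-ion-pair transition state while the fluoroalcohol-bound oxygen at C3 shields the β face, then rearomatises, which fixes the 4→6 regiochemistry, sets C4 as S (3,4-trans) and leaves the C3 oxygen in place as the (S)-alcohol; the closest known reaction type is the fluoroalcohol- or Lewis-acid-promoted Friedel–Crafts ring opening of aryl epoxides by electron-rich arenes with inversion at the benzylic carbon, together with the flavan-4-yl cation arylation used for 4→8 proanthocyanidins.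

Step 9
Reactants: 12 protected bromo dimer
Product: 13 robinetinidol-(4α→6)-gallocatechin (target)
Conditions: H2 (1 atm), Pd(OH)2/C, NaOAc (1.5 equiv), THF/MeOH/H2O, rt; then AcOH, Sephadex LH-20, lyophilised under Ar
Reagents that add atoms: none
Why: heterogeneous hydrogenolysis cleaves the ten benzyl ethers and hydrodebrominates C8 in one operation, with acetate buffering the HBr; no stereocentre is touched.

**Compound list**
1 | 4'-benzyloxy-2'-hydroxyacetophenone | CC(=O)c1ccc(OCc2ccccc2)cc1O | starting material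
2 | 3,4,5-tris(benzyloxy)benzaldehyde | O=Cc1cc(OCc2ccccc2)c(OCc2ccccc2)c(OCc2ccccc2)c1 | starting material
3 | (E)-1-[4-(benzyloxy)-2-hydroxyphenyl]-3-[3,4,5-tris(benzyloxy)phenyl]prop-2-en-1-one | O=C(/C=C/c1cc(OCc2ccccc2)c(OCc2ccccc2)c(OCc2ccccc2)c1)c1ccc(OCc2ccccc2)cc1O | intermediate
4 | racemic 7-(benzyloxy)-2-[3,4,5-tris(benzyloxy)phenyl]chroman-4-one | O=C1CC(c2cc(OCc3ccccc3)c(OCc3ccccc3)c(OCc3ccccc3)c2)Oc2cc(OCc3ccccc3)ccc21 | intermediate
5 | (2S,4S)-7-(benzyloxy)-2-[3,4,5-tris(benzyloxy)phenyl]chroman-4-ol (2,4-cis) | O[C@H]1C[C@@H](c2cc(OCc3ccccc3)c(OCc3ccccc3)c(OCc3ccccc3)c2)Oc2cc(OCc3ccccc3)ccc21 | intermediate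
6 | (2S)-7-(benzyloxy)-2-[3,4,5-tris(benzyloxy)phenyl]-2H-chromene | C1=C[C@@H](c2cc(OCc3ccccc3)c(OCc3ccccc3)c(OCc3ccccc3)c2)Oc2cc(OCc3ccccc3)ccc21 | intermediate
7 | (+)-gallocatechin, (2R,3S)-2-(3,4,5-trihydroxyphenyl)chroman-3,5,7-triol | Oc1cc(O)c2C[C@H](O)[C@@H](c3cc(O)c(O)c(O)c3)Oc2c1 | starting material
8 | (2R,3S)-5,7-bis(benzyloxy)-2-[3,4,5-tris(benzyloxy)phenyl]chroman-3-ol | c1ccccc1COc1cc(OCc3ccccc3)c2C[C@H](O)[C@@H](c3cc(OCc4ccccc4)c(OCc4ccccc4)c(OCc4ccccc4)c3)Oc2c1 | intermediate
9 | (2R,3S)-5,7-bis(benzyloxy)-8-bromo-2-[3,4,5-tris(benzyloxy)phenyl]chroman-3-ol | c1ccccc1COc1cc(OCc3ccccc3)c2C[C@H](O)[C@@H](c3cc(OCc4ccccc4)c(OCc4ccccc4)c(OCc4ccccc4)c3)Oc2c1Br | intermediate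
10 | (2R,3S)-3,5,7-tris(benzyloxy)-8-bromo-2-[3,4,5-tris(benzyloxy)phenyl]chroman | c1ccccc1COc1cc(OCc3ccccc3)c2C[C@H](OCc3ccccc3)[C@@H](c3cc(OCc4ccccc4)c(OCc4ccccc4)c(OCc4ccccc4)c3)Oc2c1Br | intermediate
11 | (2R,3S,4S)-7-(benzyloxy)-3,4-epoxy-2-[3,4,5-tris(benzyloxy)phenyl]chroman (oxirane oxygen anti to the 2-aryl group) | c1ccccc1COc1ccc2c(c1)O[C@H](c1cc(OCc3ccccc3)c(OCc3ccccc3)c(OCc3ccccc3)c1)[C@H]1O[C@@H]21 | intermediate
12 | 7,3',4',5'-tetra-O-benzyl-robinetinidol-(4α→6)-(8-bromo-3,5,7,3',4',5'-hexa-O-benzyl-gallocatechin); upper unit (2R,3S,4S) with free 3-OH, lower unit (2R,3S) | c1ccccc1COc1ccc2c(c1)O[C@H](c1cc(OCc3ccccc3)c(OCc3ccccc3)c(OCc3ccccc3)c1)[C@@H](O)[C@@H]2c1c(OCc3ccccc3)c(Br)c2c(c1OCc3ccccc3)C[C@H](OCc3ccccc3)[C@@H](c1cc(OCc3ccccc3)c(OCc3ccccc3)c(OCc3ccccc3)c1)O2 | intermediate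
13 | robinetinidol-(4α→6)-gallocatechin, (2R,3S,4S)-2-(3,4,5-trihydroxyphenyl)-4-[(2R,3S)-3,5,7-trihydroxy-2-(3,4,5-trihydroxyphenyl)chroman-6-yl]chroman-3,7-diol | Oc1ccc2c(c1)O[C@H](c1cc(O)c(O)c(O)c1)[C@@H](O)[C@@H]2c1c(O)cc2c(c1O)C[C@H](O)[C@@H](c1cc(O)c(O)c(O)c1)O2 | target

**Summary**
Total step count: 9 (step 8 runs epoxidation and coupling in one pot).
Longest linear sequence: 6 steps (steps 1, 2, 3, 4, 8, 9, from 1 and 2); the lower-unit branch is 5 steps (steps 5, 6, 7, 8, 9).

**Steps most likely to fail**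

Step 8 (the proposed new step). The oxide 11 may rearrange to the flavan-3-one by a 1,2-hydride shift, may open with partial loss of stereocontrol, or the hindered bromo-capped C6 of 10 may react too slowly. The fallback uses known chemistry, sets out from 6 and comes back at 12. Compound 6 is dihydroxylated (OsO4 cat., N-methylmorpholine N-oxide, acetone/H2O; syn addition anti to the 2-aryl group) to the 2,3-trans-3,4-cis diol (2R,3S,4S)-7-(benzyloxy)-2-[3,4,5-tris(benzyloxy)phenyl]chroman-3,4-diol F1. This diol is ionised at C4 with BF3·OEt2 in CH2Cl2 at −78 → −30 °C in the presence of 10 (the classical flavan-3,4-diol Friedel–Crafts condensation), and the 3,4-trans product 12 is separated from its 4β epimer by chromatography.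

Step 3. The resolution may be unselective on this heavily benzylated substrate, and it caps the yield at 50% per pass. The fallback sets out from 1 and comes back at 5. Compound 1 is condensed with DMF dimethyl acetal to the enaminone (E)-1-[4-(benzyloxy)-2-hydroxyphenyl]-3-(dimethylamino)prop-2-en-1-one F2, which is cyclised with HCl to 7-(benzyloxy)-4H-chromen-4-one F3. Enantioselective conjugate addition of 3,4,5-tris(benzyloxy)phenylboronic acid follows (Pd(OCOCF3)2, the t-BuPyOx enantiomer that gives the 2S series, expected to be (R), NH4PF6, H2O, ClCH2CH2Cl, 60 °C) and gives (2S)-7-(benzyloxy)-2-[3,4,5-tris(benzyloxy)phenyl]chroman-4-one F4. NaBH4 in MeOH/THF at 0 °C, with hydride delivery anti to the aryl group, then gives 5.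

Step 9. The HBr formed next to an air- and acid-sensitive pyrogallol-type polyphenol may cause catalyst poisoning or decomposition. The fallback sets out from 12 and comes back at 13. The bromine is removed first by radical reduction (Bu3SnH, AIBN, toluene, 90 °C; KF work-up) to give 7,3',4',5'-tetra-O-benzyl-robinetinidol-(4α→6)-(3,5,7,3',4',5'-hexa-O-benzyl-gallocatechin) F5. This is then hydrogenolysed (H2, Pd(OH)2/C, THF/MeOH, rt) to 13 with no acid generated.

**Further compounds**
F1 | step 8 | (2R,3S,4S)-7-(benzyloxy)-2-[3,4,5-tris(benzyloxy)phenyl]chroman-3,4-diol (2,3-trans-3,4-cis) | c1ccccc1COc1ccc2c(c1)O[C@H](c1cc(OCc3ccccc3)c(OCc3ccccc3)c(OCc3ccccc3)c1)[C@@H](O)[C@H]2O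
F2 | step 3 | (E)-1-[4-(benzyloxy)-2-hydroxyphenyl]-3-(dimethylamino)prop-2-en-1-one | CN(C)/C=C/C(=O)c1ccc(OCc2ccccc2)cc1O
F3 | step 3 | 7-(benzyloxy)-4H-chromen-4-one | O=c1ccoc2cc(OCc3ccccc3)ccc12
F4 | step 3 | (2S)-7-(benzyloxy)-2-[3,4,5-tris(benzyloxy)phenyl]chroman-4-one | O=C1C[C@@H](c2cc(OCc3ccccc3)c(OCc3ccccc3)c(OCc3ccccc3)c2)Oc2cc(OCc3ccccc3)ccc21
F5 | step 9 | 7,3',4',5'-tetra-O-benzyl-robinetinidol-(4α→6)-(3,5,7,3',4',5'-hexa-O-benzyl-gallocatechin) | c1ccccc1COc1ccc2c(c1)O[C@H](c1cc(OCc3ccccc3)c(OCc3ccccc3)c(OCc3ccccc3)c1)[C@@H](O)[C@@H]2c1c(OCc3ccccc3)cc2c(c1OCc3ccccc3)C[C@H](OCc3ccccc3)[C@@H](c1cc(OCc3ccccc3)c(OCc3ccccc3)c(OCc3ccccc3)c1)O2
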